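Start from the late end of the run: at 6.0 d the flask holds what was made before one charge gave out, so the question is which charge that was.

solid substrate 0.050 M; partner 0.0750 M (fed, over 2.0 h); time 6.0 d

    starting material + partner → single product + by-product (k1 = 1.0 M⁻¹ min⁻¹)
    starting material + partner → other mono adduct + by-product (k2 = 0.077 M⁻¹ min⁻¹)
    partner + single product → bis adduct + by-product (k3 = 2.8 M⁻¹ min⁻¹)
    partner + other mono adduct → bis adduct + by-product (k4 = 2.4 M⁻¹ min⁻¹)
    solid substrate ⇌ starting material, rate k5*(cs5 - [starting material]) while solid is left; crystals form when [starting material] > cs5 (cs5 = 4.3 mM, k5 = 0.060 min⁻¹)

1. why nothing more happens at 6.0 d, or that something still does (for what has run out or reacted, a solid counts together with what of it has only dissolved) (the partner has run out first / it is still moving / all of the solid substrate has reacted / forward and back rates have come level)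
2. the single product standing at 6.0 d, as a percentage of the solid substrate charged
3. the bis adduct standing at 6.0 d, as a percentage of the solid substrate charged

- solid substrate is a solid; its amount is given per volume of the solution
- at the start none of the solid substrate is in solution
- what has only dissolved of solid substrate counts as not reacted
- the reaction counts as stopped when no species that holds the solid substrate changes by six tenths of a point or more over the second half of the time
- run time (flask): 6.0 d

Turn the question round and ask what the solid substrate would need in order to go first. At equal concentration the single product takes up partner at 2.8 M⁻¹ min⁻¹, faster than the starting material does by the step that makes it, at 1.0 M⁻¹ min⁻¹, and the other mono adduct takes it up at 2.4 M⁻¹ min⁻¹, faster than the starting material does by the step that makes that adduct, at 0.077 M⁻¹ min⁻¹. I therefore count two partner for each substrate that reacts. That gives the partner ceiling C, the partner charge shared out at two per substrate, 75.0 %, as a share of the solid charged: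

C = 0.0750 M / (2 × 0.050 M) = 75.0 %

The solid would go first with C of at least one, and this flask is 25 percentage points short of that. With the starting material at its solubility and two partner used per substrate, the partner has a half-life of 1.25 h, far shorter than 6.0 d. The solution stands below its solubility while partner is being used, which lengthens that time, but the gap is wide enough that I expect the partner, the limiting reagent, to be gone by 6.0 d.

Treat each mono adduct as steady, made as fast as it is lost. Partner then cancels, and with the dissolved starting material at its solubility 4.3 mM:

single product: m = (1.0 M⁻¹ min⁻¹ / 2.8 M⁻¹ min⁻¹) × 4.3 mM = 3.07 % of the charge

other mono adduct: n = (0.077 M⁻¹ min⁻¹ / 2.4 M⁻¹ min⁻¹) × 4.3 mM = 0.276 % of the charge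

bis adduct: C − (m + n) / 2 = 73.3 %

The forecast says the partner has run out first, with 2.9 % single product and 73.4 % bis adduct, since “nearly every substrate that reacts goes on to bis adduct, using two partner each”. My figures differ slightly from these.

The simulation gives the partner has run out first, with 2.90 % and 73.4 %; partner stands at 0 % at 6.00 d, and 14.8 % is still solid.

At 0.135 d, the first addition and the step from single product to bis adduct were using partner at a ratio of 1.0, the two per substrate that C counts. The forecast would miss by 5 points on bis adduct with partner at 0.0700 M or 0.0800 M.

In the neighbour flask with 0.013 M of solid substrate, C is 288 %, so the solid should go first, leaving 65.3 % of the partner. That neighbour flask gives 100 % bis adduct with 0 % of the solid substrate and 65 % of the partner left.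

(The rate constants are invented, and the outcome is calculated.)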